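## Structural features

Selaginellin is a single benzene ring (ring A) with four contiguous substituents and two adjacent hydrogens (C3, C4). C1 carries an exocyclic sp2 carbon that is bonded to a 4-hydroxyphenyl ring and, through a C=C bond, to a cyclohexa-2,5-dienone ring (a p-quinone methide, the dehydrated form of a bis(4-hydroxyphenyl)aryl carbinol). C2 carries a 4-hydroxyphenyl ring, C5 a hydroxymethyl group and C6 a (4-hydroxyphenyl)ethynyl group. There is no stereocentre, and the crowded biaryl and methide axes are not configurationally fixed, so no stereochemical element has to be set. The fragile parts are the quinone methide (electrophilic at the methide carbon), the free phenols, and the benzylic alcohol ortho to the alkyne, which can add to it under π-acids or strong base. The real difficulty is the 1,2,3,4-substitution of ring A: the triaryl carbon on C1 and the sp carbon on C6 each lie between two other substituents, and C1 and C6 must be told apart without ambiguity. A further trap is that an oxygen on the C1 triaryl carbon and a carbonyl group on C6 are expected to close to a five-membered cyclic hemiketal when both are free. The key step exploits the sp carbon attached to C6 of ring A: it can enter as the carbonyl carbon of a C6 aryl ketone, and a one-carbon homologation with 1,2-aryl shift turns C6–C(=O)–Ar into C6–C≡C–Ar without any cross-coupling at the shielded C6 position.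

## Logic of the disconnections

23 ⇒ 22. Only C–O and Si–O bonds are cut: the four aryl acetals, the silyl ether on the C5 CH2O group and the C–OCH3 bond at the carbon on C1. This hides the quinone methide and the phenols in one neutral, base-stable compound, so every earlier step may use strong bases and nucleophiles. The forward step must remove all six groups in one acid treatment and leave the alkyne and the benzylic alcohol alone.

22 ⇒ 18 + 19. The C≡C unit is taken apart: the carbon on C6 returns to a carbonyl carbon, the outer sp carbon returns to 19, and the outer aryl ring returns to the carbonyl carbon. C6 is the most shielded ring position, and a carbonyl carbon can be placed there while ring A is built. The forward step must deliver 20 to a ketone between two ortho groups, and the aryl shift in 21 must be faster than insertion into neighbouring C–H bonds.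

18 ⇒ 17 ⇒ 14 + 16. After removal of the silyl group, the bond between the C6 carbonyl carbon and its aryl ring is cut. This folds the carbonyl carbon and the C5 oxygen into the lactone of 14; 16 comes from 15. A lactone takes up exactly one aryl nucleophile, and with the carbonyl tied to the C5 oxygen the oxygen on the C1 carbon (already a methyl ether) never meets a free ketone as an alkoxide. The forward step must stop after one addition.

14 ⇒ 13 ⇒ 12. Two hydrogens are put back on C2 and C5, and ring A is opened at C1–C2 and C5–C6, the retron of a [4+2] cycloaddition between a C2–C5 diene and a C6–C1 alkyne. The lactone C(=O)–O–CH2 unit becomes a tether, so the carbonyl-bearing alkyne carbon can only bond to the CH2O-bearing diene terminus; this settles which of C1 and C6 carries the triaryl carbon. The forward step needs an (E,E)-diene, a thermal cyclisation through an ester tether with a bulky alkyne terminus, and a mild dehydrogenation.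

12 ⇒ 11 + 4. The ester C–O bond is cut, which separates the diene part (4) from the alkyne part (11) that already holds two aryl rings and the methoxy group. The forward step is an esterification of an acid-sensitive allylic alcohol with a strong, conjugate-acceptor acid.

11 ⇒ 9 (via 10) ⇒ 8 ⇒ 6 + 7, and 6 ⇒ 5. The C(sp)–CO2H bond, the O–CH3 bond and the bond between the carbinol carbon and the alkyne are cut in turn; the two acetals of 6 lead back to 5. The quaternary carbon is made here because addition to 6 is unhindered, whereas the same carbon on a finished ring A would lie between two ortho groups. O-methylation of 8 also has no carbonyl group nearby to divert the alkoxide.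

4 ⇒ 3 ⇒ 1 + 2. The allylic C–O is traced back to an ester and the C4=C5 double bond is cut; 2 supplies four carbons with the 2E geometry in place. The forward olefination has to give the 4E bond.

## Other disconnections considered

Alternative 1: Ring A is cut at C4–C5 and C1–C2.
- Forward key step: a TiCl4-mediated formal [3+3] cyclocondensation (Chan–Langer type) of the 1,3-bis(silyloxy)diene A2 with the aryl β-keto acetal A3. The diene terminus attacks the acetal, the central carbon closes on the ketone by aldol condensation, and aromatisation would give salicylate A1.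
- In its favour: the regiochemistry is built in (ester on C1, phenol on C6, CH2O on C5, aryl on C2), and the phenol could be triflated and coupled with an arylethyne. No addition to a shielded ketone and no carbene would be needed; on this point it is the better plan.
- Against it here: TiCl4 must tolerate a primary silyl ether and an electron-rich aryl ketone. The Sonogashira coupling would occur at a triflate between an ester and a CH2OSi group. The C1 ester, a 2,6-disubstituted benzoate, would have to accept two aryl nucleophiles on the finished, crowded ring.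
- Comparison. Structure: the same substitution pattern is reached, but with oxygen on C6, so the C6–C(sp) bond is made by cross-coupling at the most hindered position; the chosen plan brings that carbon in with the ring. Mechanism: an ionic, Lewis-acid condensation against a neutral thermal pericyclic closure that is kinder to acetal protecting groups. Step economy: A1 should be reached in fewer steps than 14 (equal or better), but the triaryl carbon is then made by the hardest kind of addition; in the chosen plan it comes from an unhindered benzophenone.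

Alternative 2: Ring A is cut at C1–C6, C2–C3 and C4–C5.
- Forward key step: a RhCl(PPh3)3-catalysed [2+2+2] cycloaddition of the ester-tethered diyne A5 with ethyne A6. It would close ring A and the phthalide lactone of A4 in one operation.
- In its favour: three C–C bonds and two rings in one step, all aryl groups of the triaryl carbon and the C2 aryl already in place, and no regiochemical question with ethyne. On convergence it is the better plan.
- Against it here: A5 is the ester of a tertiary, doubly anisyl-stabilised propargylic alcohol; it would be hard to acylate and prone to ionise at the alkyl–oxygen bond. In A4 the lactone oxygen sits on the triaryl carbon. After one aryl addition to the lactone carbon, the keto alcohol is expected to rest as its cyclic hemiketal, so neither the open ketone needed for homologation nor a clean O-methylation is secured.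
- Comparison. Structure: both plans pass through a phthalide, but with the lactone oxygen on opposite sides; in 14 it is on the C5 CH2 group, which leaves the trityl oxygen as a fixed methyl ether. Mechanism: metal-mediated oxidative cyclisation against a thermal [4+2]; both use a tether for regiocontrol (equal). Step economy: A4 is probably reached in fewer steps (equal or better), but more steps and more uncertainty follow it.

Alternative 3: Ring A is cut at C1–C6 and C2–C3.
- Forward key step: an inverse-demand Diels–Alder reaction of the 6-alkynyl coumalate A8 with the triarylpropyne A9; loss of CO2 from the bridged lactone would give benzoate A7.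
- In its favour: the arylethynyl group, all four aryl rings and the CH2OH carbon (as ester) are present when ring A forms. No organometallic addition to a crowded carbonyl and no carbene are needed. The methide carbon is carried as C–H and oxidised at the end, which avoids the hemiketal problem altogether; on these points it is the equal or the better plan. Aromatisation needs no oxidant.
- Against it here: the cycloaddition is intermolecular between an unsymmetrical pyranone and an unsymmetrical, unactivated, bulky alkyne. The required orientation places the diarylmethyl-bearing carbon next to the alkynyl-bearing C6, the most congested arrangement, and the electronic bias of an aryl/alkyl alkyne is small. High temperature would be needed, the alkynes of A8 and A7 are competing dienophiles, and the final hydride abstraction must spare the benzylic alcohol.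
- Comparison. Structure: the full carbon skeleton would exist earlier than in the chosen route. Mechanism: both are pericyclic ring formations, but the chosen one is intramolecular, so regiochemistry is enforced and not merely biased. Step economy: probably the shortest route if the regiochemistry held; the chosen plan spends extra steps on a tether that removes this doubt.

Key step: step 11

Remarks on the design:
- The four phenols are carried as methoxymethyl (MOM) ethers in place of methyl ethers, so that one acid treatment ends the synthesis; the carbon skeletons of 18 and 22 are unchanged.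
- Because a C6 ketone next to a free C1 triaryl carbinol oxygen is expected to close to a cyclic hemiketal and to misdirect O-alkylation, the methyl ether is made on 8, before ring A exists, and the C6 carbonyl is held as a lactone until then.
- Assumption: 1 and 15 are catalogue compounds (each is otherwise one MOMCl step from the phenol).

## Route

Step 1
Reactants: 1 4-(methoxymethoxy)benzaldehyde; 2 triethyl 4-phosphonocrotonate [ethyl (2E)-4-(diethoxyphosphoryl)but-2-enoate]
Product: 3 ethyl (2E,4E)-5-[4-(methoxymethoxy)phenyl]penta-2,4-dienoate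
Conditions: LiN(SiMe3)2, THF, –78 °C → rt
Reagents that add atoms: none
Why: Vinylogous Horner–Wadsworth–Emmons olefination; the stabilised γ-phosphonate anion should give the new C4=C5 bond as the E isomer and the 2E bond comes from 2; any 4Z isomer can be removed by crystallisation or iodine equilibration.

Step 2
Reactants: 3 ethyl (2E,4E)-5-[4-(methoxymethoxy)phenyl]penta-2,4-dienoate
Product: 4 (2E,4E)-5-[4-(methoxymethoxy)phenyl]penta-2,4-dien-1-ol
Conditions: i-Bu2AlH, CH2Cl2, –78 → 0 °C; aq. potassium sodium tartrate
Reagents that add atoms: none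
Why: 1,2-Reduction of a conjugated ester to the allylic alcohol; the diene geometry and the acetal are untouched by the aluminium hydride.

Step 3
Reactants: 5 4,4'-dihydroxybenzophenone
Product: 6 bis[4-(methoxymethoxy)phenyl]methanone
Conditions: MOMCl, i-Pr2NEt, CH2Cl2, 0 °C → rt
Reagents that add atoms: chloromethyl methyl ether (MOMCl), COCCl
Why: O-Alkylation of both phenols to formaldehyde acetals, which withstand the organometallic and basic steps that follow and fall in dilute acid at the end.

Step 4
Reactants: 6 bis[4-(methoxymethoxy)phenyl]methanone; 7 ethynylmagnesium bromide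
Product: 8 1,1-bis[4-(methoxymethoxy)phenyl]prop-2-yn-1-ol
Conditions: THF, 0 °C → rt; sat. aq. NH4Cl
Reagents that add atoms: none
Why: 1,2-Addition of an alkynyl Grignard reagent to a non-enolisable diaryl ketone; the future C1 triaryl carbon gets two of its aryl rings at an unhindered acyclic stage.

Step 5
Reactants: 8 1,1-bis[4-(methoxymethoxy)phenyl]prop-2-yn-1-ol
Product: 9 1,1'-(1-methoxyprop-2-yne-1,1-diyl)bis[4-(methoxymethoxy)benzene]
Conditions: NaH, MeI, THF, 0 °C → rt
Reagents that add atoms: iodomethane (MeI), CI
Why: Williamson methylation of the tertiary propargylic alkoxide; no carbonyl group is present to capture the alkoxide, and this methoxy group later leaves from the methide carbon.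

Step 6
Reactants: 9 1,1'-(1-methoxyprop-2-yne-1,1-diyl)bis[4-(methoxymethoxy)benzene]
Product: 11 4-methoxy-4,4-bis[4-(methoxymethoxy)phenyl]but-2-ynoic acid, via lithium acetylide 10 (not isolated)
Conditions: n-BuLi, THF, –78 °C; then CO2, –78 → 0 °C; cold dilute HCl to pH 3
Reagents that add atoms: carbon dioxide, O=C=O
Why: Deprotonation of the terminal alkyne and carboxylation; the electron-poor alkynoate disfavours ionisation of the diaryl methyl ether, so a brief cold acidification should be tolerated.

Step 7
Reactants: 11 4-methoxy-4,4-bis[4-(methoxymethoxy)phenyl]but-2-ynoic acid; 4 (2E,4E)-5-[4-(methoxymethoxy)phenyl]penta-2,4-dien-1-ol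
Product: 12 (2E,4E)-5-[4-(methoxymethoxy)phenyl]penta-2,4-dien-1-yl 4-methoxy-4,4-bis[4-(methoxymethoxy)phenyl]but-2-ynoate
Conditions: DCC, DMAP (cat.), CH2Cl2, –20 → 0 °C
Reagents that add atoms: none
Why: Steglich esterification; carbodiimide activation at low temperature keeps the strong alkynoic acid from ionising the dienyl alcohol and limits conjugate addition to the ynoate.

Step 8
Reactants: 12 (2E,4E)-5-[4-(methoxymethoxy)phenyl]penta-2,4-dien-1-yl 4-methoxy-4,4-bis[4-(methoxymethoxy)phenyl]but-2-ynoate
Product: 14 7-{methoxybis[4-(methoxymethoxy)phenyl]methyl}-6-[4-(methoxymethoxy)phenyl]-2-benzofuran-1(3H)-one, via cis-3a,6-dihydro cycloadduct 13 (not isolated)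
Conditions: BHT (cat.), 1,2-dichlorobenzene (0.01 M), 150 °C; then DDQ, rt → 60 °C
Reagents that add atoms: none
Why: Intramolecular Diels–Alder reaction of an ester-tethered dienyne, in which the three-atom tether allows only the orientation that joins the carbonyl-bearing alkyne carbon to the CH2O-bearing diene terminus and the trityl-bearing carbon to the aryl-bearing terminus; the two sp3 centres of 13 (cis, from suprafacial addition to the E,E-diene) are erased when DDQ dehydrogenates the cyclohexa-1,4-diene to ring A.

Step 9
Reactants: 14 7-{methoxybis[4-(methoxymethoxy)phenyl]methyl}-6-[4-(methoxymethoxy)phenyl]-2-benzofuran-1(3H)-one; 15 1-bromo-4-(methoxymethoxy)benzene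
Product: 17 [6-(hydroxymethyl)-2-{methoxybis[4-(methoxymethoxy)phenyl]methyl}-3-[4-(methoxymethoxy)phenyl]phenyl][4-(methoxymethoxy)phenyl]methanone, via 4-(methoxymethoxy)phenyllithium 16 (not isolated)
Conditions: 15, n-BuLi, THF, –78 °C; then 14, –78 °C; sat. aq. NH4Cl at –78 °C
Reagents that add atoms: none
Why: Mono-addition of an aryllithium to a phthalide; the tetrahedral lithium lactolate should persist at –78 °C and block a second addition, and work-up opens it to the hydroxy ketone (in equilibrium with its hemiketal to the primary alcohol); the oxygen on the C1 carbon is already a methyl ether and cannot take part.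

Step 10
Reactants: 17 [6-(hydroxymethyl)-2-{methoxybis[4-(methoxymethoxy)phenyl]methyl}-3-[4-(methoxymethoxy)phenyl]phenyl][4-(methoxymethoxy)phenyl]methanone
Product: 18 {6-[(tert-butyldimethylsilyloxy)methyl]-2-{methoxybis[4-(methoxymethoxy)phenyl]methyl}-3-[4-(methoxymethoxy)phenyl]phenyl}[4-(methoxymethoxy)phenyl]methanone
Conditions: TBSCl, imidazole, DMF, rt
Reagents that add atoms: tert-butyldimethylsilyl chloride (TBSCl), CC(C)(C)[Si](C)(C)Cl
Why: Silylation of the primary alcohol traps the open keto form, since the tertiary hemiketal hydroxyl of the ring tautomer is not silylated under these conditions; neutral work-up avoids dehydration to an isobenzofuran.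

Step 11
Reactants: 18 {6-[(tert-butyldimethylsilyloxy)methyl]-2-{methoxybis[4-(methoxymethoxy)phenyl]methyl}-3-[4-(methoxymethoxy)phenyl]phenyl}[4-(methoxymethoxy)phenyl]methanone; 19 trimethylsilyldiazomethane
Product: 22 tert-butyl{[3-{methoxybis[4-(methoxymethoxy)phenyl]methyl}-4-[4-(methoxymethoxy)phenyl]-2-{[4-(methoxymethoxy)phenyl]ethynyl}phenyl]methoxy}dimethylsilane, via lithiated trimethylsilyldiazomethane 20 (not isolated), via alkylidene carbene 21 (not isolated)
Conditions: 19, n-BuLi, THF, –78 °C; then 18, –78 °C → rt; sat. aq. NH4Cl
Reagents that add atoms: none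
Why: Colvin rearrangement: 20 adds through its diazo carbon to the C6 carbonyl of 18, the β-silyl alkoxide undergoes Peterson elimination of LiOSiMe3 to a diazoalkene, and loss of N2 leaves alkylidene carbene 21. A 1,2-shift of either aryl group (ring A or the 4-(methoxymethoxy)phenyl ring) then forms the triple bond; both shifts give the same alkyne, so migratory preference does not affect the constitution. The closest known reaction type is the conversion of benzophenones into diarylalkynes with lithiated trimethylsilyldiazomethane. No ring is closed and no stereocentre is formed. The selectivity needed is within the carbene: the aryl shift has to be faster than 1,5 C–H insertion into the adjacent CH2OSi group (which would give an indene) and than attack by the ether oxygens, and the high migratory aptitude of aryl groups on alkylidene carbenes, raised further by the 4-alkoxy substituent, should secure this. The ketone has no α-hydrogen, so enolisation cannot compete with addition, and the reagent is slim at its nucleophilic carbon, which matters for a carbonyl group lying between the trityl ether and the CH2OSi group. The acetal, silyl and trityl ethers are inert to these basic, aprotic conditions. A slight excess of 19 over n-BuLi keeps free butyllithium away from the ketone.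

Step 12
Reactants: 22 tert-butyl{[3-{methoxybis[4-(methoxymethoxy)phenyl]methyl}-4-[4-(methoxymethoxy)phenyl]-2-{[4-(methoxymethoxy)phenyl]ethynyl}phenyl]methoxy}dimethylsilane
Product: 23 selaginellin, 4-{[3-(hydroxymethyl)-2-[(4-hydroxyphenyl)ethynyl]-6-(4-hydroxyphenyl)phenyl](4-hydroxyphenyl)methylidene}cyclohexa-2,5-dien-1-one
Conditions: 3 M aq. HCl, MeOH/THF, 40 °C; then aq. NaHCO3 to pH 6–7
Reagents that add atoms: none
Why: Acid-catalysed acetal and silyl ether cleavage frees the four phenols and the benzylic alcohol while the trityl methyl ether ionises to a delocalised triaryl cation, which on neutralisation loses a phenolic proton to give the quinone methide; methanol captures the CH2 units as dimethoxymethane, and dilute acid at this temperature should not protonate the diarylalkyne.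

## Compound list

1 | 4-(methoxymethoxy)benzaldehyde | COCOc1ccc(C=O)cc1 | starting material
2 | triethyl 4-phosphonocrotonate, ethyl (2E)-4-(diethoxyphosphoryl)but-2-enoate | CCOC(=O)/C=C/CP(=O)(OCC)OCC | starting material
3 | ethyl (2E,4E)-5-[4-(methoxymethoxy)phenyl]penta-2,4-dienoate | CCOC(=O)/C=C/C=C/c1ccc(OCOC)cc1 | intermediate
4 | (2E,4E)-5-[4-(methoxymethoxy)phenyl]penta-2,4-dien-1-ol | OC/C=C/C=C/c1ccc(OCOC)cc1 | intermediate
5 | 4,4'-dihydroxybenzophenone | O=C(c1ccc(O)cc1)c1ccc(O)cc1 | starting material
6 | bis[4-(methoxymethoxy)phenyl]methanone | O=C(c1ccc(OCOC)cc1)c1ccc(OCOC)cc1 | intermediate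
7 | ethynylmagnesium bromide | C#C[Mg]Br | starting material
8 | 1,1-bis[4-(methoxymethoxy)phenyl]prop-2-yn-1-ol | C#CC(O)(c1ccc(OCOC)cc1)c1ccc(OCOC)cc1 | intermediate
9 | 1,1'-(1-methoxyprop-2-yne-1,1-diyl)bis[4-(methoxymethoxy)benzene] | C#CC(OC)(c1ccc(OCOC)cc1)c1ccc(OCOC)cc1 | intermediate
10 | lithium acetylide of 9, {3-methoxy-3,3-bis[4-(methoxymethoxy)phenyl]prop-1-yn-1-yl}lithium | [Li]C#CC(OC)(c1ccc(OCOC)cc1)c1ccc(OCOC)cc1 | intermediate (not isolated)
11 | 4-methoxy-4,4-bis[4-(methoxymethoxy)phenyl]but-2-ynoic acid | OC(=O)C#CC(OC)(c1ccc(OCOC)cc1)c1ccc(OCOC)cc1 | intermediate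
12 | (2E,4E)-5-[4-(methoxymethoxy)phenyl]penta-2,4-dien-1-yl 4-methoxy-4,4-bis[4-(methoxymethoxy)phenyl]but-2-ynoate | COCOc1ccc(/C=C/C=C/COC(=O)C#CC(OC)(c2ccc(OCOC)cc2)c2ccc(OCOC)cc2)cc1 | intermediate
13 | cis-7-{methoxybis[4-(methoxymethoxy)phenyl]methyl}-6-[4-(methoxymethoxy)phenyl]-3a,6-dihydro-2-benzofuran-1(3H)-one (racemic; H-3a and H-6 on the same face, one enantiomer drawn) | O=C1OC[C@H]2C=C[C@@H](c3ccc(OCOC)cc3)C(=C12)C(OC)(c1ccc(OCOC)cc1)c1ccc(OCOC)cc1 | intermediate (not isolated)
14 | 7-{methoxybis[4-(methoxymethoxy)phenyl]methyl}-6-[4-(methoxymethoxy)phenyl]-2-benzofuran-1(3H)-one | O=C1OCc2ccc(-c3ccc(OCOC)cc3)c(c12)C(OC)(c1ccc(OCOC)cc1)c1ccc(OCOC)cc1 | intermediate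
15 | 1-bromo-4-(methoxymethoxy)benzene | COCOc1ccc(Br)cc1 | starting material
16 | 4-(methoxymethoxy)phenyllithium | [Li]c1ccc(OCOC)cc1 | intermediate (not isolated)
17 | [6-(hydroxymethyl)-2-{methoxybis[4-(methoxymethoxy)phenyl]methyl}-3-[4-(methoxymethoxy)phenyl]phenyl][4-(methoxymethoxy)phenyl]methanone (in equilibrium with its cyclic hemiketal) | COCOc1ccc(cc1)C(=O)c1c(CO)ccc(-c2ccc(OCOC)cc2)c1C(OC)(c1ccc(OCOC)cc1)c1ccc(OCOC)cc1 | intermediate
18 | {6-[(tert-butyldimethylsilyloxy)methyl]-2-{methoxybis[4-(methoxymethoxy)phenyl]methyl}-3-[4-(methoxymethoxy)phenyl]phenyl}[4-(methoxymethoxy)phenyl]methanone | COCOc1ccc(cc1)C(=O)c1c(CO[Si](C)(C)C(C)(C)C)ccc(-c2ccc(OCOC)cc2)c1C(OC)(c1ccc(OCOC)cc1)c1ccc(OCOC)cc1 | intermediate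
19 | trimethylsilyldiazomethane | C[Si](C)(C)C=[N+]=[N-] | starting material
20 | lithiated trimethylsilyldiazomethane, [diazo(trimethylsilyl)methyl]lithium | C[Si](C)(C)C([Li])=[N+]=[N-] | intermediate (not isolated)
21 | alkylidene carbene, 2-aryl-2-[4-(methoxymethoxy)phenyl]ethenylidene derived from 18 | COCOc1ccc(cc1)C(=[C])c1c(CO[Si](C)(C)C(C)(C)C)ccc(-c2ccc(OCOC)cc2)c1C(OC)(c1ccc(OCOC)cc1)c1ccc(OCOC)cc1 | intermediate (not isolated)
22 | tert-butyl{[3-{methoxybis[4-(methoxymethoxy)phenyl]methyl}-4-[4-(methoxymethoxy)phenyl]-2-{[4-(methoxymethoxy)phenyl]ethynyl}phenyl]methoxy}dimethylsilane | COCOc1ccc(cc1)C#Cc1c(CO[Si](C)(C)C(C)(C)C)ccc(-c2ccc(OCOC)cc2)c1C(OC)(c1ccc(OCOC)cc1)c1ccc(OCOC)cc1 | intermediate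
23 | selaginellin, 4-{[3-(hydroxymethyl)-2-[(4-hydroxyphenyl)ethynyl]-6-(4-hydroxyphenyl)phenyl](4-hydroxyphenyl)methylidene}cyclohexa-2,5-dien-1-one | O=C1C=CC(=C(c2ccc(O)cc2)c2c(-c3ccc(O)cc3)ccc(CO)c2C#Cc2ccc(O)cc2)C=C1 | target

## Step count and least certain steps

Total step count: 12. Longest linear sequence: 10 steps (5 → 6 → 8 → 9 → 11 → 12 → 14 → 17 → 18 → 22 → 23, steps 3 to 12).

Step 11 (key step). Most likely to go wrong: the diazo carbanion may fail to reach the carbonyl carbon, which is shielded by the trityl ether on one side and the CH2OSi group on the other. Once the carbene forms, it may be diverted by insertion into the neighbouring CH2O C–H bonds. Fallback (sets out from 14, returns at 22): avoid any addition at the crowded ketone.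
- Reduce the lactone with i-Bu2AlH at –78 °C to the lactol 7-{methoxybis[4-(methoxymethoxy)phenyl]methyl}-6-[4-(methoxymethoxy)phenyl]-1,3-dihydro-2-benzofuran-1-ol F1.
- Homologate the open hydroxy aldehyde form with dimethyl (1-diazo-2-oxopropyl)phosphonate and K2CO3 in MeOH (Ohira–Bestmann conditions) to the terminal alkyne {2-ethynyl-3-{methoxybis[4-(methoxymethoxy)phenyl]methyl}-4-[4-(methoxymethoxy)phenyl]phenyl}methanol F2.
- Silylate (TBSCl, imidazole) to tert-butyl{[2-ethynyl-3-{methoxybis[4-(methoxymethoxy)phenyl]methyl}-4-[4-(methoxymethoxy)phenyl]phenyl]methoxy}dimethylsilane F3.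
- Couple F3 with the iodo analogue of 15 under Sonogashira conditions (Pd(PPh3)4, CuI as copper iodide, Et3N) to reach 22. The coupling then takes place at the open alkyne terminus and not at a ring A carbon.

Step 8. Most likely to go wrong: slow cyclisation, because the ester must adopt its disfavoured s-cis conformation and the trityl-bearing alkyne carbon must bond next to the aryl-bearing diene terminus; thermal ionisation or allylic transposition of the electron-rich dienyl ester and oligomerisation can then take over. Fallback (sets out from 4 and 1, returns at 17): build ring A by an intermolecular cycloaddition with a symmetrical dienophile and tell the two carbonyl groups apart afterwards through the C5 oxygen.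
- Silylate 4 (Et3SiCl, imidazole) to triethyl{[(2E,4E)-5-[4-(methoxymethoxy)phenyl]penta-2,4-dien-1-yl]oxy}silane F4.
- Add 7 to 1, metallate the alkynyl alkoxide in the same flask with EtMgBr and add a second equivalent of 1, giving 1,4-bis[4-(methoxymethoxy)phenyl]but-2-yne-1,4-diol F5; oxidise with MnO2 to 1,4-bis[4-(methoxymethoxy)phenyl]but-2-yne-1,4-dione F6.
- Combine F4 and F6 in toluene at 90 °C to the cis-cyclohexa-1,4-diene adduct F7; DDQ gives {3-[4-(methoxymethoxy)phenyl]-6-[(triethylsilyloxy)methyl]-1,2-phenylene}bis{[4-(methoxymethoxy)phenyl]methanone} F8.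
- PPTS in MeOH/HC(OMe)3 removes the silyl group and closes the C5 oxygen on the C6 ketone, the only one it can reach, to the cyclic methyl ketal {1-methoxy-1,6-bis[4-(methoxymethoxy)phenyl]-1,3-dihydro-2-benzofuran-7-yl}[4-(methoxymethoxy)phenyl]methanone F9.
- 16 adds to the one remaining ketone and MeI/DMPU methylates the alkoxide to 1-methoxy-7-{methoxybis[4-(methoxymethoxy)phenyl]methyl}-1,6-bis[4-(methoxymethoxy)phenyl]-1,3-dihydro-2-benzofuran F10.
- Hydrolysis of the ketal in a pH 4–5 acetate buffer, too weak to ionise the trityl ether, releases 17.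
- This path has no tether penalty, but it asks for an aryllithium addition to a ketone between two ortho groups, which is why it is the second choice.

Step 9. Most likely to go wrong: over-addition after early collapse of the lactolate, or no addition because the trityl ether shields the lactone carbonyl from its peri position. Fallback (sets out from 14, returns at 18):
- Reduce to lactol F1 as described for step 11.
- Add 16 (2 equiv) to F1, whose open hydroxy aldehyde form is far less shielded, to give the diol [6-(hydroxymethyl)-2-{methoxybis[4-(methoxymethoxy)phenyl]methyl}-3-[4-(methoxymethoxy)phenyl]phenyl][4-(methoxymethoxy)phenyl]methanol F11.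
- Silylate the primary hydroxyl selectively (TBSCl, imidazole, 0 °C) to {6-[(tert-butyldimethylsilyloxy)methyl]-2-{methoxybis[4-(methoxymethoxy)phenyl]methyl}-3-[4-(methoxymethoxy)phenyl]phenyl}[4-(methoxymethoxy)phenyl]methanol F12.
- Oxidise the diaryl carbinol with Dess–Martin periodinane/NaHCO3 to 18.

Step 7. Most likely to go wrong: ionisation of the electron-rich dienyl alcohol by the strong alkynoic acid (allylic transposition, ether formation) and conjugate addition of the acyl-transfer catalyst to the ynoate. Fallback (sets out from 4, returns at 12): reverse the roles of the partners. Convert 4 with CBr4/PPh3 at –20 °C into 1-[(1E,3E)-5-bromopenta-1,3-dien-1-yl]-4-(methoxymethoxy)benzene F13 and O-alkylate the caesium salt of 11 (Cs2CO3, DMF, 0 °C) with it.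

## Further compounds

F1 | step 11 | 7-{methoxybis[4-(methoxymethoxy)phenyl]methyl}-6-[4-(methoxymethoxy)phenyl]-1,3-dihydro-2-benzofuran-1-ol (racemic) | OC1OCc2ccc(-c3ccc(OCOC)cc3)c(c12)C(OC)(c1ccc(OCOC)cc1)c1ccc(OCOC)cc1
F2 | step 11 | {2-ethynyl-3-{methoxybis[4-(methoxymethoxy)phenyl]methyl}-4-[4-(methoxymethoxy)phenyl]phenyl}methanol | C#Cc1c(CO)ccc(-c2ccc(OCOC)cc2)c1C(OC)(c1ccc(OCOC)cc1)c1ccc(OCOC)cc1
F3 | step 11 | tert-butyl{[2-ethynyl-3-{methoxybis[4-(methoxymethoxy)phenyl]methyl}-4-[4-(methoxymethoxy)phenyl]phenyl]methoxy}dimethylsilane | C#Cc1c(CO[Si](C)(C)C(C)(C)C)ccc(-c2ccc(OCOC)cc2)c1C(OC)(c1ccc(OCOC)cc1)c1ccc(OCOC)cc1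
F4 | step 8 | triethyl{[(2E,4E)-5-[4-(methoxymethoxy)phenyl]penta-2,4-dien-1-yl]oxy}silane | CC[Si](CC)(CC)OC/C=C/C=C/c1ccc(OCOC)cc1
F5 | step 8 | 1,4-bis[4-(methoxymethoxy)phenyl]but-2-yne-1,4-diol (mixture of meso and racemic forms) | OC(C#CC(O)c1ccc(OCOC)cc1)c1ccc(OCOC)cc1
F6 | step 8 | 1,4-bis[4-(methoxymethoxy)phenyl]but-2-yne-1,4-dione | O=C(C#CC(=O)c1ccc(OCOC)cc1)c1ccc(OCOC)cc1
F7 | step 8 | cis-{3-[4-(methoxymethoxy)phenyl]-6-[(triethylsilyloxy)methyl]cyclohexa-1,4-diene-1,2-diyl}bis{[4-(methoxymethoxy)phenyl]methanone} (racemic, one enantiomer drawn) | COCOc1ccc(cc1)C(=O)C1=C(C(=O)c2ccc(OCOC)cc2)[C@@H](c2ccc(OCOC)cc2)C=C[C@H]1CO[Si](CC)(CC)CC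
F8 | step 8 | {3-[4-(methoxymethoxy)phenyl]-6-[(triethylsilyloxy)methyl]-1,2-phenylene}bis{[4-(methoxymethoxy)phenyl]methanone} | COCOc1ccc(cc1)C(=O)c1c(CO[Si](CC)(CC)CC)ccc(-c2ccc(OCOC)cc2)c1C(=O)c1ccc(OCOC)cc1
F9 | step 8 | {1-methoxy-1,6-bis[4-(methoxymethoxy)phenyl]-1,3-dihydro-2-benzofuran-7-yl}[4-(methoxymethoxy)phenyl]methanone (racemic) | COCOc1ccc(cc1)C(=O)c1c(-c2ccc(OCOC)cc2)ccc2COC(OC)(c3ccc(OCOC)cc3)c12
F10 | step 8 | 1-methoxy-7-{methoxybis[4-(methoxymethoxy)phenyl]methyl}-1,6-bis[4-(methoxymethoxy)phenyl]-1,3-dihydro-2-benzofuran (racemic) | COC(c1ccc(OCOC)cc1)(c1ccc(OCOC)cc1)c1c(-c2ccc(OCOC)cc2)ccc2COC(OC)(c3ccc(OCOC)cc3)c12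
F11 | step 9 | [6-(hydroxymethyl)-2-{methoxybis[4-(methoxymethoxy)phenyl]methyl}-3-[4-(methoxymethoxy)phenyl]phenyl][4-(methoxymethoxy)phenyl]methanol (racemic) | COCOc1ccc(cc1)C(O)c1c(CO)ccc(-c2ccc(OCOC)cc2)c1C(OC)(c1ccc(OCOC)cc1)c1ccc(OCOC)cc1
F12 | step 9 | {6-[(tert-butyldimethylsilyloxy)methyl]-2-{methoxybis[4-(methoxymethoxy)phenyl]methyl}-3-[4-(methoxymethoxy)phenyl]phenyl}[4-(methoxymethoxy)phenyl]methanol (racemic) | COCOc1ccc(cc1)C(O)c1c(CO[Si](C)(C)C(C)(C)C)ccc(-c2ccc(OCOC)cc2)c1C(OC)(c1ccc(OCOC)cc1)c1ccc(OCOC)cc1
F13 | step 7 | 1-[(1E,3E)-5-bromopenta-1,3-dien-1-yl]-4-(methoxymethoxy)benzene | BrC/C=C/C=C/c1ccc(OCOC)cc1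
A1 | alternative 1 | methyl 2-hydroxy-6-(4-methoxyphenyl)-3-(triisopropylsilyloxymethyl)benzoate | COC(=O)c1c(O)c(CO[Si](C(C)C)(C(C)C)C(C)C)ccc1-c1ccc(OC)cc1
A2 | alternative 1 | 1-methoxy-1,3-bis(trimethylsilyloxy)-5-(triisopropylsilyloxy)penta-1,3-diene (mixture of double-bond isomers) | COC(O[Si](C)(C)C)=CC(O[Si](C)(C)C)=CCO[Si](C(C)C)(C(C)C)C(C)C
A3 | alternative 1 | 3,3-dimethoxy-1-(4-methoxyphenyl)propan-1-one | COc1ccc(cc1)C(=O)CC(OC)OC
A4 | alternative 2 | 3,3,4-tris(4-methoxyphenyl)-7-(tert-butyldimethylsilyloxymethyl)isobenzofuran-1(3H)-one | O=C1OC(c2ccc(OC)cc2)(c2ccc(OC)cc2)c2c(-c3ccc(OC)cc3)ccc(CO[Si](C)(C)C(C)(C)C)c12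
A5 | alternative 2 | 1,1,3-tris(4-methoxyphenyl)prop-2-yn-1-yl 4-(tert-butyldimethylsilyloxy)but-2-ynoate | COc1ccc(cc1)C#CC(OC(=O)C#CCO[Si](C)(C)C(C)(C)C)(c1ccc(OC)cc1)c1ccc(OC)cc1
A6 | alternative 2 | ethyne | C#C
A7 | alternative 3 | methyl 3-[bis(4-methoxyphenyl)methyl]-4-(4-methoxyphenyl)-2-[(4-methoxyphenyl)ethynyl]benzoate | COC(=O)c1ccc(-c2ccc(OC)cc2)c(C(c2ccc(OC)cc2)c2ccc(OC)cc2)c1C#Cc1ccc(OC)cc1
A8 | alternative 3 | methyl 6-[(4-methoxyphenyl)ethynyl]-2-oxo-2H-pyran-5-carboxylate | COC(=O)C1=C(C#Cc2ccc(OC)cc2)OC(=O)C=C1
A9 | alternative 3 | 1,1',1''-(prop-1-yne-1,3,3-triyl)tris(4-methoxybenzene) | COc1ccc(cc1)C#CC(c1ccc(OC)cc1)c1ccc(OC)cc1
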